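**Plan**

- Retrosynthesis: cut the C3–aroyl bond first, then both bridgehead–prenyl bonds (C5–C and C1–C) together, then ring A at C1–C2 and C4–C5 (malonyl unit C2–C3–C4), then the C8–homoprenyl and C8–methyl bonds, and last ring B at C1=C8 and C6–C7, down to geranyl bromide, acetonitrile and methyl vinyl ketone. Numbering: bridgeheads C1 and C5; C2–C3–C4 the trione bridge of ring A; C6–C7–C8 the carbon bridge of ring B; C9 the bridging ketone.
- Forward: ring B is made first by an organocatalytic Michael addition and aldol condensation; C8 is built by two copper-catalysed conjugate additions; ring A is closed by double C-acylation with malonyl dichloride; the core is masked as its C4 methyl enol ether with a silyl block on C3; both prenyl groups go on; aroylation and deprotection finish.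
- Enabling feature: C1 and C5 carry the same prenyl group and both flank the C9 ketone, and in the bicyclo[3.3.1]nonane cage each bridgehead can hold its substituent only exo. Both quaternary centres, including C1 beside quaternary C8, can therefore be completed last from bridgehead carbanions with no stereochemical choice.
- Stereochemistry: C7 comes from the catalyst-controlled Michael addition (S); C8 from addition of the homoprenyl copper reagent anti to the C7 geranyl group; the sense of C1/C5 from ring A closing on the face of ring B opposite geranyl. The key step keeps the bridgehead configurations.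

Key step: step 12

Shorthand: geranyl = (2E)-3,7-dimethylocta-2,6-dien-1-yl; prenyl = 3-methylbut-2-en-1-yl; homoprenyl = 4-methylpent-3-en-1-yl. In the bicyclic compounds the C1/C5 substituent (H or prenyl) is exo, geranyl is equatorial on the chair of ring B (anti to the C2–C4 bridge), and at C8 methyl is axial (anti to that bridge) and homoprenyl equatorial.

Assumption: O-methylation of trione 15 is taken to occur at O4, the oxygen remote from quaternary C8; the O2 isomer, if formed, would be separated and would converge on the same target after the last step.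

**Route**

Step 1
Reactants: 1 geranyl bromide; 2 acetonitrile
Product: 3 (4E)-5,9-dimethyldeca-4,8-dienenitrile
Conditions: n-BuLi, MeCN (3 equiv), THF, −78 °C; then 1, −78 °C → rt
Reagents that add atoms: acetonitrile (2), CC#N
Why: Lithiated acetonitrile displaces the primary allylic bromide by SN2 (nitrile anion alkylation), excess anion suppressing double alkylation and leaving the E olefin untouched.

Step 2
Reactants: 3 (4E)-5,9-dimethyldeca-4,8-dienenitrile
Product: 4 (4E)-5,9-dimethyldeca-4,8-dienal
Conditions: i-Bu2AlH, CH2Cl2, −78 °C; then aq. potassium sodium tartrate, rt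
Reagents that add atoms: water, O
Why: Partial reduction of the nitrile with one hydride equivalent stops at the N-aluminio imine, which hydrolyses to the aldehyde on work-up (DIBAL nitrile reduction).

Step 3
Reactants: 4 (4E)-5,9-dimethyldeca-4,8-dienal; 5 methyl vinyl ketone
Product: 6 (2S)-2-geranyl-5-oxohexanal
Conditions: (S)-2-[methoxy(diphenyl)methyl]pyrrolidine (5 mol %), ethyl 3,4-dihydroxybenzoate (20 mol %), neat, 4 °C
Reagents that add atoms: methyl vinyl ketone (5), CC(=O)C=C
Why: Enamine-catalysed asymmetric Michael addition of a linear aldehyde to the enone, in which the diphenyl(methoxy)methyl group shields one face of the E-enamine so that the enone adds to the open Si face and sets the future C7 as S.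

Step 4
Reactants: 6 (2S)-2-geranyl-5-oxohexanal
Product: 7 (4S)-4-geranylcyclohex-2-en-1-one
Conditions: LiOH, i-PrOH, rt
Reagents that add atoms: none
Why: Intramolecular aldol condensation of the methyl ketone onto the aldehyde closes ring B, the aldehyde serving only as electrophile so that its α-stereocentre is kept.

Step 5
Reactants: 7 (4S)-4-geranylcyclohex-2-en-1-one
Product: 8 (3S,4S)-4-geranyl-3-methyl-1-(trimethylsilyloxy)cyclohex-1-ene (methyl trans to geranyl)
Conditions: MeMgBr, CuBr·SMe2 (10 mol %), Me3SiCl, HMPA, THF, −78 °C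
Reagents that add atoms: methylmagnesium bromide, C[Mg]Br; chlorotrimethylsilane, C[Si](C)(C)Cl
Why: Copper-catalysed conjugate addition of the Grignard reagent with silyl trapping gives the regiodefined enol ether, methyl entering anti to the C4 geranyl group at a centre that the next step erases.

Step 6
Reactants: 8 (3S,4S)-4-geranyl-3-methyl-1-(trimethylsilyloxy)cyclohex-1-ene
Product: 9 (4S)-4-geranyl-3-methylcyclohex-2-en-1-one
Conditions: Pd(OAc)2 (1.05 equiv), MeCN, rt
Reagents that add atoms: none
Why: Saegusa–Ito oxidation, in which the palladium enolate formed from the silyl enol ether can undergo β-hydride elimination only toward C3, giving the β-methyl enone without touching the C4 stereocentre.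

Step 7
Reactants: 9 (4S)-4-geranyl-3-methylcyclohex-2-en-1-one; 10 5-bromo-2-methylpent-2-ene
Product: 12 (3R,4S)-4-geranyl-3-methyl-3-homoprenylcyclohexan-1-one (homoprenyl trans to geranyl), via trimethylsilyl enol ether 11 (not isolated)
Conditions: 10, Mg, THF (Grignard reagent); CuBr·SMe2 (20 mol %), Me3SiCl, HMPA, THF, −78 → −40 °C; then 1 M aq. HCl, 0 °C
Reagents that add atoms: 5-bromo-2-methylpent-2-ene (10) as its Grignard reagent, CC(C)=CCCBr; chlorotrimethylsilane, C[Si](C)(C)Cl (silicon present in 11 only)
Why: Copper-catalysed 1,4-addition to the β-methyl enone, in which the C4 geranyl group sits pseudoaxial to avoid A(1,2) strain with the C3 methyl and the nucleophile adds axially on the opposite face, so that homoprenyl ends up trans to geranyl at the new quaternary centre (future C8) before acid work-up hydrolyses 11.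

Step 8
Reactants: 12 (3R,4S)-4-geranyl-3-methyl-3-homoprenylcyclohexan-1-one
Product: 13 kinetic trimethylsilyl enol ether of 12 (double bond C1=C6, away from the quaternary carbon)
Conditions: LiN(i-Pr)2, THF, −78 °C; then Me3SiCl
Reagents that add atoms: chlorotrimethylsilane, C[Si](C)(C)Cl
Why: Kinetic deprotonation by lithium diisopropylamide takes the C6 methylene remote from the quaternary carbon and O-silylation fixes that enolate as the less substituted silyl enol ether.

Step 9
Reactants: 13 kinetic trimethylsilyl enol ether; 14 malonyl dichloride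
Product: 15 4-hydroxy-7-geranyl-8-methyl-8-homoprenylbicyclo[3.3.1]non-3-ene-2,9-dione (trione in its enol form, hydrogen exo at C1 and C5)
Conditions: 14, Et2O, −20 °C → rt; then KOH, BnEt3NCl, H2O, rt; acidify
Reagents that add atoms: malonyl dichloride (14), O=C(Cl)CC(=O)Cl
Why: Effenberger cyclisation, in which C-acylation at the enol ether carbon is followed by a second, intramolecular C-acylation at the other α-carbon to close ring A as the 2,4-dione, and because the epimerisable acyl chain must be axial the bridge closes on the face opposite the C7 geranyl group so that ring B stays a chair with geranyl equatorial, fixing C1 and C5.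

Step 10
Reactants: 15 bicyclic trione
Product: 16 4-methoxy-7-geranyl-8-methyl-8-homoprenylbicyclo[3.3.1]non-3-ene-2,9-dione
Conditions: Me2SO4, K2CO3, acetone, reflux
Reagents that add atoms: dimethyl sulfate, COS(=O)(=O)OC
Why: O-alkylation of the vinylogous acid by a hard methylating agent, expected at O4 because O2 lies beside C8 and its equatorial homoprenyl group.

Step 11
Reactants: 16 C4 methyl enol ether
Product: 17 4-methoxy-3-(trimethylsilyl)-7-geranyl-8-methyl-8-homoprenylbicyclo[3.3.1]non-3-ene-2,9-dione
Conditions: LiTMP (from 2,2,6,6-tetramethylpiperidine, n-BuLi), Me3SiCl, THF, −78 °C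
Reagents that add atoms: chlorotrimethylsilane, C[Si](C)(C)Cl
Why: Directed vinylic lithiation at C3, between the carbonyl and methoxy oxygens, is the fastest metalation with this base even when bridgehead hydrogens are present, and C-silylation then blocks the position.

Step 12
Reactants: 17 C3-silylated methyl enol ether; 18 prenyl bromide (two equivalents react)
Product: 20 4-methoxy-1,5-diprenyl-3-(trimethylsilyl)-7-geranyl-8-methyl-8-homoprenylbicyclo[3.3.1]non-3-ene-2,9-dione, via C5-monoprenyl intermediate 19 (not isolated)
Conditions: LiTMP (1.3 equiv), THF, −78 °C; 18 (1.2 equiv), −78 → −30 °C; recool to −78 °C, LiTMP (2 equiv); 18 (3 equiv), −78 → 0 °C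
Reagents that add atoms: prenyl bromide (18), CC(C)=CCBr
Why: LiTMP removes the exo hydrogen at C5 to give a pyramidal bridgehead carbanion, held by lithium coordination to the C9 carbonyl and C4 methoxy oxygens and unable to planarise into an enolate, which attacks the CH2 carbon of prenyl bromide (SN2) to give 19, and the second charge of base then removes C1–H, flanked by the C2 and C9 carbonyls, so that the same alkylation gives 20. The closest known reaction type is the bridgehead lithiation–alkylation of bicyclo[3.3.1]nonane-2,4,9-trione methyl enol ethers with hindered lithium amides, including at bridgeheads beside a quaternary carbon, here repeated in one flask. No ring closes in this step. Both new quaternary stereocentres, C5 and C1, are controlled by the cage alone, since each bridgehead carbanion keeps its configuration and only the exo bond can form, so the prenyl groups replace the hydrogens with retention. The step needs metalation at the bridgeheads and not at C3, which the C3 trimethylsilyl group guarantees, and C-alkylation without attack on the C9 ketone, which LiTMP (no β-hydrogen, too hindered to add) and the absence of any other acidic C–H secure. Should C1 be metalated before C5, the same product 20 results.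

Step 13
Reactants: 20 diprenylated C3-silyl compound
Product: 21 4-methoxy-1,5-diprenyl-7-geranyl-8-methyl-8-homoprenylbicyclo[3.3.1]non-3-ene-2,9-dione
Conditions: Bu4NF, wet THF, 0 °C
Reagents that add atoms: none
Why: Fluoride-induced protodesilylation of the α-silyl enone restores C3–H, no other silyl group being present.

Step 14
Reactants: 22 3-hydroxybenzoic acid
Product: 23 tert-butyldimethylsilyl 3-(tert-butyldimethylsilyloxy)benzoate
Conditions: t-BuMe2SiCl (2.2 equiv), imidazole, DMF, rt
Reagents that add atoms: tert-butyldimethylsilyl chloride, CC(C)(C)[Si](C)(C)Cl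
Why: Imidazole-promoted silylation converts both the phenol and the carboxylic acid into their silyl derivatives.

Step 15
Reactants: 23 bis-silylated hydroxybenzoic acid
Product: 24 3-(tert-butyldimethylsilyloxy)benzoyl chloride
Conditions: (COCl)2, DMF (cat.), CH2Cl2, 0 °C → rt
Reagents that add atoms: oxalyl chloride, O=C(Cl)C(=O)Cl
Why: The Vilsmeier-type chloroiminium species converts the silyl ester directly into the acid chloride under neutral conditions that leave the aryl silyl ether intact.

Step 16
Reactants: 21 desilylated diprenyl enol ether; 24 3-(tert-butyldimethylsilyloxy)benzoyl chloride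
Product: 25 3-[3-(tert-butyldimethylsilyloxy)benzoyl]-4-methoxy-1,5-diprenyl-7-geranyl-8-methyl-8-homoprenylbicyclo[3.3.1]non-3-ene-2,9-dione
Conditions: LiTMP, THF, −78 °C; then 24 (3 equiv), −78 → −20 °C
Reagents that add atoms: 3-(tert-butyldimethylsilyloxy)benzoyl chloride (24), CC(C)(C)[Si](C)(C)Oc1cccc(C(Cl)=O)c1
Why: With both bridgeheads quaternary, C3–H is the only acidic site, and the oxygen-flanked vinyllithium is C-acylated by the aroyl chloride, as established for benzoylation of the analogous 1,5-diprenyl enol ethers.

Step 17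
Reactants: 25 aroylated methyl enol ether silyl ether
Product: 27 target CNP0285073.1, via phenol methyl enol ether 26 (not isolated)
Conditions: LiOH, dioxane/H2O, rt → 90 °C; then dil. aq. HCl
Reagents that add atoms: lithium hydroxide, [Li+].[OH-]
Why: Hydroxide first cleaves the aryl O–Si bond and then adds to C4 of the doubly acyl-activated vinylogous ester and expels methoxide (addition–elimination), the product staying protected as its enolate until acidification.

**Compound list**

1 | geranyl bromide | CC(C)=CCC/C(C)=C/CBr | starting material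
2 | acetonitrile | CC#N | starting material
3 | (4E)-5,9-dimethyldeca-4,8-dienenitrile | CC(C)=CCC/C(C)=C/CCC#N | intermediate
4 | (4E)-5,9-dimethyldeca-4,8-dienal | CC(C)=CCC/C(C)=C/CCC=O | intermediate
5 | methyl vinyl ketone | CC(=O)C=C | starting material
6 | (2S)-2-geranyl-5-oxohexanal | CC(C)=CCC/C(C)=C/C[C@@H](C=O)CCC(C)=O | intermediate
7 | (4S)-4-geranylcyclohex-2-en-1-one | CC(C)=CCC/C(C)=C/C[C@@H]1CCC(=O)C=C1 | intermediate
8 | (3S,4S)-4-geranyl-3-methyl-1-(trimethylsilyloxy)cyclohex-1-ene | CC(C)=CCC/C(C)=C/C[C@@H]1CCC(O[Si](C)(C)C)=C[C@H]1C | intermediate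
9 | (4S)-4-geranyl-3-methylcyclohex-2-en-1-one | CC(C)=CCC/C(C)=C/C[C@@H]1CCC(=O)C=C1C | intermediate
10 | 5-bromo-2-methylpent-2-ene | CC(C)=CCCBr | starting material
11 | trimethylsilyl enol ether of 12, double bond toward the quaternary carbon | CC(C)=CCC/C(C)=C/C[C@@H]1CCC(O[Si](C)(C)C)=C[C@@]1(C)CCC=C(C)C | intermediate
12 | (3R,4S)-4-geranyl-3-methyl-3-homoprenylcyclohexan-1-one | CC(C)=CCC/C(C)=C/C[C@@H]1CCC(=O)C[C@@]1(C)CCC=C(C)C | intermediate
13 | kinetic trimethylsilyl enol ether of 12, double bond away from the quaternary carbon | CC(C)=CCC/C(C)=C/C[C@@H]1CC=C(O[Si](C)(C)C)C[C@@]1(C)CCC=C(C)C | intermediate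
14 | malonyl dichloride | O=C(Cl)CC(=O)Cl | starting material
15 | 4-hydroxy-7-geranyl-8-methyl-8-homoprenylbicyclo[3.3.1]non-3-ene-2,9-dione | CC(C)=CCC/C(C)=C/C[C@@H]1C[C@@H]2C(=O)[C@@H](C(=O)C=C2O)[C@@]1(C)CCC=C(C)C | intermediate
16 | 4-methoxy-7-geranyl-8-methyl-8-homoprenylbicyclo[3.3.1]non-3-ene-2,9-dione | CC(C)=CCC/C(C)=C/C[C@@H]1C[C@@H]2C(=O)[C@@H](C(=O)C=C2OC)[C@@]1(C)CCC=C(C)C | intermediate
17 | C3-trimethylsilyl derivative of 16 | CC(C)=CCC/C(C)=C/C[C@@H]1C[C@@H]2C(=O)[C@@H](C(=O)C([Si](C)(C)C)=C2OC)[C@@]1(C)CCC=C(C)C | intermediate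
18 | prenyl bromide | CC(C)=CCBr | starting material
19 | 5-prenyl derivative of 17 | CC(C)=CCC/C(C)=C/C[C@@H]1C[C@]2(CC=C(C)C)C(=O)[C@@H](C(=O)C([Si](C)(C)C)=C2OC)[C@@]1(C)CCC=C(C)C | intermediate
20 | 1,5-diprenyl derivative of 17 | CC(C)=CCC/C(C)=C/C[C@@H]1C[C@]2(CC=C(C)C)C(=O)[C@@](CC=C(C)C)(C(=O)C([Si](C)(C)C)=C2OC)[C@@]1(C)CCC=C(C)C | intermediate
21 | 4-methoxy-1,5-diprenyl-7-geranyl-8-methyl-8-homoprenylbicyclo[3.3.1]non-3-ene-2,9-dione | CC(C)=CCC/C(C)=C/C[C@@H]1C[C@]2(CC=C(C)C)C(=O)[C@@](CC=C(C)C)(C(=O)C=C2OC)[C@@]1(C)CCC=C(C)C | intermediate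
22 | 3-hydroxybenzoic acid | OC(=O)c1cccc(O)c1 | starting material
23 | tert-butyldimethylsilyl 3-(tert-butyldimethylsilyloxy)benzoate | CC(C)(C)[Si](C)(C)OC(=O)c1cccc(O[Si](C)(C)C(C)(C)C)c1 | intermediate
24 | 3-(tert-butyldimethylsilyloxy)benzoyl chloride | CC(C)(C)[Si](C)(C)Oc1cccc(C(Cl)=O)c1 | intermediate
25 | 3-[3-(tert-butyldimethylsilyloxy)benzoyl] derivative of 21 | CC(C)=CCC/C(C)=C/C[C@@H]1C[C@]2(CC=C(C)C)C(=O)[C@@](CC=C(C)C)(C(=O)C(C(=O)c3cccc(O[Si](C)(C)C(C)(C)C)c3)=C2OC)[C@@]1(C)CCC=C(C)C | intermediate
26 | 3-(3-hydroxybenzoyl) derivative of 21 (free phenol, methyl enol ether) | CC(C)=CCC/C(C)=C/C[C@@H]1C[C@]2(CC=C(C)C)C(=O)[C@@](CC=C(C)C)(C(=O)C(C(=O)c3cccc(O)c3)=C2OC)[C@@]1(C)CCC=C(C)C | intermediate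
27 | CNP0285073.1, 4-hydroxy-3-(3-hydroxybenzoyl)-1,5-diprenyl-7-geranyl-8-methyl-8-homoprenylbicyclo[3.3.1]non-3-ene-2,9-dione | CC(C)=CCC/C(C)=C/C[C@@H]1C[C@]2(CC=C(C)C)C(=O)[C@@](CC=C(C)C)(C(=O)C(C(=O)c3cccc(O)c3)=C2O)[C@@]1(C)CCC=C(C)C | target

**Step count**

Total steps: 17. Longest linear sequence: 15 (steps 1–13, 16 and 17); steps 14 and 15 make the acid chloride 24.

**Steps most likely to fail, with fallbacks**

Step 12 (key step). The first metalation must occur at C5, a bridgehead that lies beside the enol-ether carbon C4 and not beside a ring A ketone. If that deprotonation is slow, or if the second cycle stalls because base is consumed by prenyl bromide still in the flask, starting material or mono-alkylated material would remain. The fallback forms the C5–prenyl bond by ordinary ketone enolate alkylation before ring A exists and leaves only the C1 bridgehead, flanked by two carbonyls, for lithiation. It sets out from ketone 12. The kinetic enolate (LiN(i-Pr)2, THF, −78 °C) is alkylated with prenyl bromide 18 to give the 6-prenyl ketone F1 (either epimer at the new centre serves). Thermodynamic silylation (Me3SiOTf, Et3N, CH2Cl2) gives the tetrasubstituted silyl enol ether F2. Effenberger cyclisation with 14 gives the 5-prenyl trione F3, whose bridgehead quaternary centre forms at the unhindered α-carbon. O-methylation (Me2SO4, K2CO3) gives the C4 methyl enol ether F4. C3 silylation (LiTMP, Me3SiCl) then gives 19, where the sequence rejoins the route, and a single LiTMP/prenyl bromide cycle at C1 completes 20.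

Step 9. The double C-acylation competes with O-acylation to pyranone-type products, and the hydrogen chloride released may attack the trisubstituted olefins of the three side chains, so that little trione is obtained. The fallback builds ring A in two stages from ketone 12. Condensation with pyrrolidine (cat. TsOH, benzene, water removal) gives the enamine F5. α,α′-Annulation with acryloyl chloride (MeCN, reflux, then aqueous work-up) gives the bicyclo[3.3.1]nonane-2,9-dione F6, the bridge again closing anti to geranyl. Dehydrogenation with IBX (DMSO/toluene, 70 °C) gives the 3-ene-2,9-dione F7. Tsuji–Wacker oxidation of the enone (Na2PdCl4 cat., t-BuOOH, AcOH/H2O, 50 °C) installs the C4 oxygen and returns to the route at trione 15.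

Step 16. The C3 vinyllithium sits between two prenylated quaternary bridgeheads; slow C-acylation, O-acylation, or a second addition to the new aryl ketone would erode the yield. The fallback sets out from 21 and uses a smaller electrophile at the aldehyde oxidation level. 3-Hydroxybenzaldehyde is silylated (t-BuMe2SiCl, imidazole) to 3-(tert-butyldimethylsilyloxy)benzaldehyde F8. The C3 lithium reagent from 21 (LiTMP, THF, −78 °C) is added to it to give the secondary carbinol F9 (either epimer; the centre is erased next). Dess–Martin periodinane oxidation returns to the route at 25.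

Further compounds
F1 | step 12 | (3R,4R)-4-geranyl-3-methyl-3-homoprenyl-6-prenylcyclohexan-1-one, drawn as the equatorial C6 epimer | CC(C)=CCC/C(C)=C/C[C@@H]1C[C@H](CC=C(C)C)C(=O)C[C@@]1(C)CCC=C(C)C
F2 | step 12 | tetrasubstituted trimethylsilyl enol ether of F1 | CC(C)=CCC/C(C)=C/C[C@@H]1CC(CC=C(C)C)=C(O[Si](C)(C)C)C[C@@]1(C)CCC=C(C)C
F3 | step 12 | 4-hydroxy-5-prenyl-7-geranyl-8-methyl-8-homoprenylbicyclo[3.3.1]non-3-ene-2,9-dione | CC(C)=CCC/C(C)=C/C[C@@H]1C[C@]2(CC=C(C)C)C(=O)[C@@H](C(=O)C=C2O)[C@@]1(C)CCC=C(C)C
F4 | step 12 | 4-methoxy-5-prenyl-7-geranyl-8-methyl-8-homoprenylbicyclo[3.3.1]non-3-ene-2,9-dione | CC(C)=CCC/C(C)=C/C[C@@H]1C[C@]2(CC=C(C)C)C(=O)[C@@H](C(=O)C=C2OC)[C@@]1(C)CCC=C(C)C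
F5 | step 9 | pyrrolidine enamine of 12, double bond away from the quaternary carbon | CC(C)=CCC/C(C)=C/C[C@@H]1CC=C(N2CCCC2)C[C@@]1(C)CCC=C(C)C
F6 | step 9 | 7-geranyl-8-methyl-8-homoprenylbicyclo[3.3.1]nonane-2,9-dione | CC(C)=CCC/C(C)=C/C[C@@H]1C[C@@H]2C(=O)[C@@H](C(=O)CC2)[C@@]1(C)CCC=C(C)C
F7 | step 9 | 7-geranyl-8-methyl-8-homoprenylbicyclo[3.3.1]non-3-ene-2,9-dione | CC(C)=CCC/C(C)=C/C[C@@H]1C[C@@H]2C(=O)[C@@H](C(=O)C=C2)[C@@]1(C)CCC=C(C)C
F8 | step 16 | 3-(tert-butyldimethylsilyloxy)benzaldehyde | CC(C)(C)[Si](C)(C)Oc1cccc(C=O)c1
F9 | step 16 | C3 hydroxy[3-(tert-butyldimethylsilyloxy)phenyl]methyl derivative of 21, carbinol centre undefined | CC(C)=CCC/C(C)=C/C[C@@H]1C[C@]2(CC=C(C)C)C(=O)[C@@](CC=C(C)C)(C(=O)C(C(O)c3cccc(O[Si](C)(C)C(C)(C)C)c3)=C2OC)[C@@]1(C)CCC=C(C)C
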